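**Plan**

- Locants: the isoquinoline is numbered C1–C8a; the naphthalene carries primes, with C8′ bonded to C5. Ring A′ is C1′, C2′ (methyl), C3′, C4′ (OMe), C4a′, C8a′; ring B′ is C4a′, C5′ (OMe), C6′, C7′, C8′, C8a′.
- The retrosynthesis removes the N-Boc group and a surplus C1′ hydroxyl, then opens ring A′ at C4′–C3′, C2′–C1′ and C1′–C8a′ into a chromium methoxycarbene (C4′), propyne (C3′, C2′) and CO (C1′). Ring A′ has exactly this 3+2+1 pattern, and the C5′ methoxy group blocks the second ortho site.
- Further cuts are C4′–C4a′ (aryllithium plus Cr(CO)6), the biaryl bond C5–C8′ (Suzuki coupling), C1–C8a (Pictet–Spengler) and C4–C4a (aryl Grignard opening of a cyclic sulfamidate).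
- Forward, the nitrogen ring of the tetrahydroisoquinoline closes first, ring B′ is attached next as a plain anisole with no ortho group on its side of the axis, and ring A′ is annulated last, so the peri ring that crowds the C5–C8′ bond arrives after that bond exists.
- The only stereocentre, C3 (S), is bought with the L-alaninol-derived sulfamidate 2; no later step touches it.

Key step: step 8

Assumption: the target is drawn without a configuration at the C5–C8′ axis, so the axis is left uncontrolled; the route fixes C3 as (S) and would give both rotamers about the axis if rotation is slow.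

**Step 1**
Reactants: 1 1-bromo-3,5-dimethoxybenzene; 2 tert-butyl (4S)-4-methyl-1,2,3-oxathiazolidine-3-carboxylate 2,2-dioxide
Product: 5 tert-butyl N-[(2S)-1-(3,5-dimethoxyphenyl)propan-2-yl]carbamate, via aryl Grignard reagent 3 (not isolated), via ring-opened N-sulfamate salt 4 (not isolated)
Conditions: Mg, I2 (cat.), THF, reflux; then 2, CuI (10 mol%), THF, −30 °C to rt; then 10% aq. citric acid, rt
Reagents that add atoms: none
Why: Copper-catalysed ring opening of a cyclic sulfamidate by an aryl Grignard reagent is an SN2 attack at the primary C–O carbon, one atom away from the stereocentre, so the (S) configuration of 2 should pass unchanged, and mild aqueous acid should hydrolyse the N-sulfamate while the Boc group stays.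

**Step 2**
Reactants: 5 tert-butyl N-[(2S)-1-(3,5-dimethoxyphenyl)propan-2-yl]carbamate
Product: 7 (3S)-6,8-dimethoxy-3-methyl-1,2,3,4-tetrahydroisoquinoline, via primary amine trifluoroacetate 6 (not isolated)
Conditions: TFA, CH2Cl2, rt; evaporate; then 37% aq. CH2O (1.1 equiv), 1 M aq. HCl, EtOH, 60 °C; aq. NaOH work-up
Reagents that add atoms: formaldehyde, C=O
Why: Acidolysis of the Boc group followed by a Pictet–Spengler cyclisation should close the C1–C8a bond at a ring position ortho to one methoxy group and para to the other; the two such positions are equivalent by symmetry, so one regioisomer is expected, and C3 is not involved.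

**Step 3**
Reactants: 7 (3S)-6,8-dimethoxy-3-methyl-1,2,3,4-tetrahydroisoquinoline
Product: 8 tert-butyl (3S)-6,8-dimethoxy-3-methyl-3,4-dihydro-1H-isoquinoline-2-carboxylate
Conditions: Boc2O, Et3N, CH2Cl2, rt
Reagents that add atoms: di-tert-butyl dicarbonate, CC(C)(C)OC(=O)OC(=O)OC(C)(C)C
Why: N-acylation of the secondary amine as its tert-butyl carbamate removes the N–H, which would otherwise be brominated in step 4, bind palladium in steps 5 and 6 and be methylated or add to the carbene in step 7.

**Step 4**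
Reactants: 8 tert-butyl (3S)-6,8-dimethoxy-3-methyl-3,4-dihydro-1H-isoquinoline-2-carboxylate
Product: 9 tert-butyl (3S)-5-bromo-6,8-dimethoxy-3-methyl-3,4-dihydro-1H-isoquinoline-2-carboxylate
Conditions: NBS (1.0 equiv), MeCN, 0 °C
Reagents that add atoms: N-bromosuccinimide, O=C1CCC(=O)N1Br
Why: Electrophilic aromatic bromination should go to C5, which is para to the C8 methoxy group and ortho to the C6 methoxy group, in preference to C7, which lies between the two methoxy groups and is only ortho-activated; this is the usual outcome for 3,5-dimethoxy-alkylbenzenes.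

**Step 5**
Reactants: 9 tert-butyl (3S)-5-bromo-6,8-dimethoxy-3-methyl-3,4-dihydro-1H-isoquinoline-2-carboxylate
Product: 10 tert-butyl (3S)-6,8-dimethoxy-3-methyl-5-(4,4,5,5-tetramethyl-1,3,2-dioxaborolan-2-yl)-3,4-dihydro-1H-isoquinoline-2-carboxylate
Conditions: B2pin2, Pd2(dba)3 (2 mol%), XPhos (8 mol%), KOAc, dioxane, 100 °C
Reagents that add atoms: bis(pinacolato)diboron, CC1(C)OB(OC1(C)C)B1OC(C)(C)C(C)(C)O1
Why: Miyaura borylation with a bulky biarylphosphine ligand is suited to electron-rich aryl bromides with two ortho substituents and avoids any organolithium next to the carbamate.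

**Step 6**
Reactants: 10 tert-butyl (3S)-6,8-dimethoxy-3-methyl-5-(4,4,5,5-tetramethyl-1,3,2-dioxaborolan-2-yl)-3,4-dihydro-1H-isoquinoline-2-carboxylate; 11 2-bromo-4-iodoanisole
Product: 12 tert-butyl (3S)-5-(3-bromo-4-methoxyphenyl)-6,8-dimethoxy-3-methyl-3,4-dihydro-1H-isoquinoline-2-carboxylate
Conditions: 11 (1.5 equiv), Pd(PPh3)4 (5 mol%), K3PO4, DME/H2O, 80 °C
Reagents that add atoms: none
Why: In this Suzuki–Miyaura coupling zerovalent palladium should insert into the C–I bond much faster than into the C–Br bond, so the bromine ortho to the methoxy group is kept for step 7; the iodide has no ortho substituent, so only the boronate side of the new C5–C8′ bond is hindered.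

**Step 7**
Reactants: 12 tert-butyl (3S)-5-(3-bromo-4-methoxyphenyl)-6,8-dimethoxy-3-methyl-3,4-dihydro-1H-isoquinoline-2-carboxylate; 13 chromium hexacarbonyl
Product: 16 pentacarbonyl{methoxy[2-methoxy-5-((3S)-2-Boc-6,8-dimethoxy-3-methyl-3,4-dihydro-1H-isoquinolin-5-yl)phenyl]methylidene}chromium, via aryllithium 14 (not isolated), via lithium acylchromate 15 (not isolated)
Conditions: t-BuLi (2.05 equiv), THF, −78 °C; then 13, −78 °C to 0 °C; evaporate; then Me3OBF4 (1.2 equiv), CH2Cl2, 0 °C; argon throughout
Reagents that add atoms: trimethyloxonium tetrafluoroborate, C[O+](C)C.F[B-](F)(F)F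
Why: This is the Fischer carbene synthesis: bromine–lithium exchange at −78 °C should outrun deprotonation next to the carbamate, the methoxy-stabilised aryllithium should add to a CO ligand of Cr(CO)6, and the anionic acylchromate oxygen is far more nucleophilic toward the oxonium salt than the carbamate.

**Step 8**
Reactants: 16 pentacarbonyl{methoxy[2-methoxy-5-((3S)-2-Boc-6,8-dimethoxy-3-methyl-3,4-dihydro-1H-isoquinolin-5-yl)phenyl]methylidene}chromium; 17 propyne
Product: 19 tert-butyl (3S)-5-(8-hydroxy-4,5-dimethoxy-7-methylnaphthalen-1-yl)-6,8-dimethoxy-3-methyl-3,4-dihydro-1H-isoquinoline-2-carboxylate, via tricarbonylchromium naphthol complex 18 (not isolated)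
Conditions: 17 (3 equiv, solution in THF), THF (0.05 M), sealed vessel, argon, 50 °C; then brief exposure to air in EtOAc, rt, filtration through silica
Reagents that add atoms: none
Why: Thermal loss of a cis CO ligand from 16, possibly helped by transient chelation of the ortho methoxy group, should let propyne bind and insert into the Cr=C bond to give a vinylcarbene; CO insertion then gives a chromium-bound dienylketene that closes and enolises to the naphthol, held as the Cr(CO)3 complex 18 until air releases it. This is the Dötz benzannulation of an aryl(alkoxy)carbene complex of zerovalent chromium with a terminal alkyne, and the closest models are 2,5-disubstituted aryl complexes, which also close next to a substituent. Ring A′ closes by 6π-electrocyclisation of the ketene carbon C1′ onto the free ortho carbon C8a′ (a formal 3+2+1 assembly forming C4′–C3′, C2′–C1′ and C1′–C8a′), followed by tautomerisation. No stereocentre is formed and C3 is remote from the reacting atoms; the C5–C8′ axis becomes hindered in this step and is not controlled. The step needs alkyne regioselectivity, which should follow from the larger alkyne substituent (methyl against hydrogen) ending next to the CO-derived carbon, and site selectivity of closure, which is secured because the other ortho position carries the methoxy group that becomes C5′-OMe; naphthol formation over indene formation is favoured by chromium in an ethereal solvent at moderate temperature.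

**Step 9**
Reactants: 19 tert-butyl (3S)-5-(8-hydroxy-4,5-dimethoxy-7-methylnaphthalen-1-yl)-6,8-dimethoxy-3-methyl-3,4-dihydro-1H-isoquinoline-2-carboxylate
Product: 20 tert-butyl (3S)-5-[4,5-dimethoxy-7-methyl-8-(trifluoromethylsulfonyloxy)naphthalen-1-yl]-6,8-dimethoxy-3-methyl-3,4-dihydro-1H-isoquinoline-2-carboxylate
Conditions: Tf2O (1.2 equiv), pyridine, CH2Cl2, −20 °C to 0 °C, argon, on freshly prepared 19
Reagents that add atoms: trifluoromethanesulfonic anhydride, O=S(=O)(OS(=O)(=O)C(F)(F)F)C(F)(F)F
Why: O-sulfonylation of the naphthol with the small, highly reactive anhydride should succeed even though the C1′ hydroxyl sits between the C2′ methyl and the peri aryl group, and it also protects the oxidation-prone 4-methoxy-1-naphthol at once; a tertiary Boc carbamate tolerates these conditions at low temperature.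

**Step 10**
Reactants: 20 tert-butyl (3S)-5-[4,5-dimethoxy-7-methyl-8-(trifluoromethylsulfonyloxy)naphthalen-1-yl]-6,8-dimethoxy-3-methyl-3,4-dihydro-1H-isoquinoline-2-carboxylate
Product: 21 tert-butyl (3S)-5-(4,5-dimethoxy-7-methylnaphthalen-1-yl)-6,8-dimethoxy-3-methyl-3,4-dihydro-1H-isoquinoline-2-carboxylate
Conditions: Pd(OAc)2 (10 mol%), dppf (12 mol%), HCO2H, Et3N, DMF, 90 °C
Reagents that add atoms: none
Why: Palladium-catalysed reduction of an aryl triflate by triethylammonium formate proceeds by oxidative addition, formate exchange, decarboxylation to an aryl palladium hydride and reductive elimination; the chelating ferrocenyl diphosphine is chosen because the C1′ triflate is crowded and electron-rich.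

**Step 11**
Reactants: 21 tert-butyl (3S)-5-(4,5-dimethoxy-7-methylnaphthalen-1-yl)-6,8-dimethoxy-3-methyl-3,4-dihydro-1H-isoquinoline-2-carboxylate
Product: 22 (3S)-5-(4,5-dimethoxy-7-methylnaphthalen-1-yl)-6,8-dimethoxy-3-methyl-1,2,3,4-tetrahydroisoquinoline
Conditions: TFA/CH2Cl2 (1:4), 0 °C to rt; aq. NaHCO3 work-up
Reagents that add atoms: none
Why: Acidolysis of the tert-butyl carbamate should free the secondary amine without affecting the aryl methyl ethers or the C3 stereocentre, which is not enolisable.

**Compound list**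

1 | 1-bromo-3,5-dimethoxybenzene | COc1cc(Br)cc(OC)c1 | starting material
2 | tert-butyl (4S)-4-methyl-1,2,3-oxathiazolidine-3-carboxylate 2,2-dioxide (catalogue N-Boc cyclic sulfamidate of L-alaninol) | C[C@H]1COS(=O)(=O)N1C(=O)OC(C)(C)C | starting material
3 | (3,5-dimethoxyphenyl)magnesium bromide (formed in the flask) | COc1cc([Mg]Br)cc(OC)c1 | intermediate
4 | bromomagnesium N-Boc-N-[(2S)-1-(3,5-dimethoxyphenyl)propan-2-yl]sulfamate (formed in the flask) | COc1cc(C[C@H](C)N(C(=O)OC(C)(C)C)S(=O)(=O)[O-])cc(OC)c1.[Mg+]Br | intermediate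
5 | tert-butyl N-[(2S)-1-(3,5-dimethoxyphenyl)propan-2-yl]carbamate | COc1cc(C[C@H](C)NC(=O)OC(C)(C)C)cc(OC)c1 | intermediate
6 | (2S)-1-(3,5-dimethoxyphenyl)propan-2-amine (present as its trifluoroacetate, formed in the flask) | COc1cc(C[C@H](C)N)cc(OC)c1 | intermediate
7 | (3S)-6,8-dimethoxy-3-methyl-1,2,3,4-tetrahydroisoquinoline | COc1cc(OC)cc2c1CN[C@@H](C)C2 | intermediate
8 | tert-butyl (3S)-6,8-dimethoxy-3-methyl-3,4-dihydro-1H-isoquinoline-2-carboxylate | COc1cc(OC)cc2c1CN(C(=O)OC(C)(C)C)[C@@H](C)C2 | intermediate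
9 | tert-butyl (3S)-5-bromo-6,8-dimethoxy-3-methyl-3,4-dihydro-1H-isoquinoline-2-carboxylate | COc1cc(OC)c(Br)c2c1CN(C(=O)OC(C)(C)C)[C@@H](C)C2 | intermediate
10 | tert-butyl (3S)-6,8-dimethoxy-3-methyl-5-(4,4,5,5-tetramethyl-1,3,2-dioxaborolan-2-yl)-3,4-dihydro-1H-isoquinoline-2-carboxylate | COc1cc(OC)c(B3OC(C)(C)C(C)(C)O3)c2c1CN(C(=O)OC(C)(C)C)[C@@H](C)C2 | intermediate
11 | 2-bromo-4-iodoanisole | COc1ccc(I)cc1Br | starting material
12 | tert-butyl (3S)-5-(3-bromo-4-methoxyphenyl)-6,8-dimethoxy-3-methyl-3,4-dihydro-1H-isoquinoline-2-carboxylate | COc1cc(OC)c(-c3ccc(OC)c(Br)c3)c2c1CN(C(=O)OC(C)(C)C)[C@@H](C)C2 | intermediate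
13 | chromium hexacarbonyl, Cr(CO)6 | O=C=[Cr](=C=O)(=C=O)(=C=O)(=C=O)=C=O | starting material
14 | aryllithium from 12, lithium in place of bromine (formed in the flask) | COc1cc(OC)c(-c3ccc(OC)c([Li])c3)c2c1CN(C(=O)OC(C)(C)C)[C@@H](C)C2 | intermediate
15 | lithium pentacarbonyl(aroyl)chromate from 14 and Cr(CO)6 (formed in the flask) | [Li+].[O-]C(=[Cr](=C=O)(=C=O)(=C=O)(=C=O)=C=O)c1cc(-c2c(OC)cc(OC)c3CN(C(=O)OC(C)(C)C)[C@@H](C)Cc23)ccc1OC | intermediate
16 | pentacarbonyl{methoxy[2-methoxy-5-((3S)-2-Boc-6,8-dimethoxy-3-methyl-3,4-dihydro-1H-isoquinolin-5-yl)phenyl]methylidene}chromium | COC(=[Cr](=C=O)(=C=O)(=C=O)(=C=O)=C=O)c1cc(-c2c(OC)cc(OC)c3CN(C(=O)OC(C)(C)C)[C@@H](C)Cc23)ccc1OC | intermediate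
17 | propyne | CC#C | starting material
18 | tricarbonylchromium complex of naphthol 19, metal bound η6 to ring A′ (formed in the flask) | COc1ccc(-c2c(OC)cc(OC)c3CN(C(=O)OC(C)(C)C)[C@@H](C)Cc23)c2c(O)c(C)cc(OC)c12.[Cr].[C-]#[O+].[C-]#[O+].[C-]#[O+] | intermediate
19 | tert-butyl (3S)-5-(8-hydroxy-4,5-dimethoxy-7-methylnaphthalen-1-yl)-6,8-dimethoxy-3-methyl-3,4-dihydro-1H-isoquinoline-2-carboxylate (C1′ naphthol) | COc1ccc(-c2c(OC)cc(OC)c3CN(C(=O)OC(C)(C)C)[C@@H](C)Cc23)c2c(O)c(C)cc(OC)c12 | intermediate
20 | tert-butyl (3S)-5-[4,5-dimethoxy-7-methyl-8-(trifluoromethylsulfonyloxy)naphthalen-1-yl]-6,8-dimethoxy-3-methyl-3,4-dihydro-1H-isoquinoline-2-carboxylate (C1′ triflate) | COc1ccc(-c2c(OC)cc(OC)c3CN(C(=O)OC(C)(C)C)[C@@H](C)Cc23)c2c(OS(=O)(=O)C(F)(F)F)c(C)cc(OC)c12 | intermediate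
21 | tert-butyl (3S)-5-(4,5-dimethoxy-7-methylnaphthalen-1-yl)-6,8-dimethoxy-3-methyl-3,4-dihydro-1H-isoquinoline-2-carboxylate | COc1cc(OC)c(-c2ccc(OC)c3c(OC)cc(C)cc23)c2c1CN(C(=O)OC(C)(C)C)[C@@H](C)C2 | intermediate
22 | (3S)-5-(4,5-dimethoxy-7-methylnaphthalen-1-yl)-6,8-dimethoxy-3-methyl-1,2,3,4-tetrahydroisoquinoline | COc1cc(OC)c(-c2ccc(OC)c3c(OC)cc(C)cc23)c2c1CN[C@@H](C)C2 | target

**Step count**

Total: 11 steps. Longest linear sequence: 11 steps (from 1 or 2 to 22); compounds 11, 13 and 17 enter as purchased materials.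

**Steps most likely to fail**

1. Step 8. The ring closure has to occur at the ortho carbon next to the bulky isoquinolinyl group, so the vinylketene may be diverted to cyclobutenone, furan or indene products, or the complex may decompose before taking up the alkyne. The fallback sets out from boronate 10 and comes back at 21, building the naphthalene before the biaryl bond. Commercial 2-bromo-4-chloroanisole would undergo bromine–lithium exchange (t-BuLi, THF, −78 °C) to (5-chloro-2-methoxyphenyl)lithium F1, which would add to Cr(CO)6 to give the lithium acylchromate F2, and methylation with Me3OBF4 would give pentacarbonyl[(5-chloro-2-methoxyphenyl)(methoxy)methylidene]chromium F3. Benzannulation of F3 with propyne 17, now closing next to a small chlorine atom, would give the tricarbonylchromium chloronaphthol complex F4 and, after air work-up, 8-chloro-4,5-dimethoxy-2-methylnaphthalen-1-ol F5. Triflation (Tf2O, pyridine) would give 8-chloro-4,5-dimethoxy-2-methylnaphthalen-1-yl trifluoromethanesulfonate F6, and triflate-selective reduction (Pd(OAc)2, PPh3, HCO2H, Et3N, DMF) would give 1-chloro-4,5-dimethoxy-7-methylnaphthalene F7. A Suzuki coupling for hindered partners (Pd(OAc)2, SPhos, K3PO4, toluene/H2O, 100 °C) would join F7 to 10 and give 21 directly.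

2. Step 7. The organolithium stage may suffer proton transfer from C1–H2 beside the carbamate or from C7–H between the two methoxy groups, or addition to the carbamate, and the oxonium salt may cost the Boc group. The fallback sets out from boronate 10 and comes back at 16 without any organolithium. Suzuki coupling of 10 with commercial methyl 5-iodo-2-methoxybenzoate (Pd(PPh3)4, K3PO4, DME/H2O) would give methyl 5-[(3S)-2-Boc-6,8-dimethoxy-3-methyl-3,4-dihydro-1H-isoquinolin-5-yl]-2-methoxybenzoate F8. Saponification (LiOH, THF/H2O) would give the carboxylic acid F9, and 1-chloro-N,N,2-trimethylprop-1-en-1-amine in CH2Cl2, a neutral reagent that spares the Boc group, would give the acid chloride F10. In a second flask Cr(CO)6 13 would be reduced with KC8 in THF to dipotassium pentacarbonylchromate F11. Acylation of F11 by F10 at −78 °C would give the potassium acylchromate F12, which would be methylated with Me3OBF4 as in step 7 to give 16.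

3. Step 10. Oxidative addition into the crowded, electron-rich C1′ triflate may be slow, so that S–O cleavage back to the naphthol or catalyst decay takes over. The fallback sets out from naphthol 19 and comes back at 21 by hydrogenolysis of a heteroaryl ether. Naphthol 19 would be treated with 5-chloro-1-phenyl-1H-tetrazole and K2CO3 in DMF to give the 1-phenyl-1H-tetrazol-5-yl ether F13. Hydrogenolysis of F13 (H2, 10% palladium on carbon, EtOH/THF, 40 °C) would cleave the C1′–O bond and give 21.

**Further compounds**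

F1 | step 8 | (5-chloro-2-methoxyphenyl)lithium | COc1ccc(Cl)cc1[Li]
F2 | step 8 | lithium pentacarbonyl(5-chloro-2-methoxybenzoyl)chromate | [Li+].[O-]C(=[Cr](=C=O)(=C=O)(=C=O)(=C=O)=C=O)c1cc(Cl)ccc1OC
F3 | step 8 | pentacarbonyl[(5-chloro-2-methoxyphenyl)(methoxy)methylidene]chromium | COC(=[Cr](=C=O)(=C=O)(=C=O)(=C=O)=C=O)c1cc(Cl)ccc1OC
F4 | step 8 | tricarbonylchromium complex of 8-chloro-4,5-dimethoxy-2-methylnaphthalen-1-ol | COc1ccc(Cl)c2c(O)c(C)cc(OC)c12.[Cr].[C-]#[O+].[C-]#[O+].[C-]#[O+]
F5 | step 8 | 8-chloro-4,5-dimethoxy-2-methylnaphthalen-1-ol | COc1ccc(Cl)c2c(O)c(C)cc(OC)c12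
F6 | step 8 | 8-chloro-4,5-dimethoxy-2-methylnaphthalen-1-yl trifluoromethanesulfonate | COc1ccc(Cl)c2c(OS(=O)(=O)C(F)(F)F)c(C)cc(OC)c12
F7 | step 8 | 1-chloro-4,5-dimethoxy-7-methylnaphthalene | COc1ccc(Cl)c2cc(C)cc(OC)c12
F8 | step 7 | methyl 5-[(3S)-2-Boc-6,8-dimethoxy-3-methyl-3,4-dihydro-1H-isoquinolin-5-yl]-2-methoxybenzoate | COC(=O)c1cc(-c2c(OC)cc(OC)c3CN(C(=O)OC(C)(C)C)[C@@H](C)Cc23)ccc1OC
F9 | step 7 | 5-[(3S)-2-Boc-6,8-dimethoxy-3-methyl-3,4-dihydro-1H-isoquinolin-5-yl]-2-methoxybenzoic acid | OC(=O)c1cc(-c2c(OC)cc(OC)c3CN(C(=O)OC(C)(C)C)[C@@H](C)Cc23)ccc1OC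
F10 | step 7 | 5-[(3S)-2-Boc-6,8-dimethoxy-3-methyl-3,4-dihydro-1H-isoquinolin-5-yl]-2-methoxybenzoyl chloride | ClC(=O)c1cc(-c2c(OC)cc(OC)c3CN(C(=O)OC(C)(C)C)[C@@H](C)Cc23)ccc1OC
F11 | step 7 | dipotassium pentacarbonylchromate, K2Cr(CO)5 | [K+].[K+].O=C=[Cr-2](=C=O)(=C=O)(=C=O)=C=O
F12 | step 7 | potassium pentacarbonyl(aroyl)chromate, potassium analogue of 15 | [K+].[O-]C(=[Cr](=C=O)(=C=O)(=C=O)(=C=O)=C=O)c1cc(-c2c(OC)cc(OC)c3CN(C(=O)OC(C)(C)C)[C@@H](C)Cc23)ccc1OC
F13 | step 10 | tert-butyl (3S)-5-[4,5-dimethoxy-7-methyl-8-(1-phenyl-1H-tetrazol-5-yloxy)naphthalen-1-yl]-6,8-dimethoxy-3-methyl-3,4-dihydro-1H-isoquinoline-2-carboxylate | COc1ccc(-c2c(OC)cc(OC)c3CN(C(=O)OC(C)(C)C)[C@@H](C)Cc23)c2c(Oc3nnnn3-c3ccccc3)c(C)cc(OC)c12
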